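**Plan**

Locants: ring C1 (OAc), C2 (CMe2), C3 (CH bearing the chain), C4 (=CH2), C5, C6; chain C1′–C17′.
Cuts: O–acetyl; C1′–C2′ (sulfonyl carbanion + allylic bromide, a C10 ring unit + a C20 chain); C4=CH2 (Wittig); ring bonds C2–C3 and C3–C4, so that C3 leaves the ring as a diazo carbon; in the chain C3′=C4′ (stabilised ylide) and C5′–C6′ (ester enolate + farnesyl bromide).
Enabling feature: C3 lies between the quaternary C2 and the sp2 C4, and its chain carbon C1′ is cis-1,3 to the C1 oxygen. Without C3 the ring is achiral 2,2-dimethylcyclopentane-1,3-dione, and the unit O–C1′(=O)–C3(=N2) is the diazoacetate of its mono-reduced form.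
Forward: the cyclopentane comes first. The tethered diazo carbon adds to the ring ketone and the CMe2 carbon shifts onto it (cyclopentane → cyclohexane, bridged by a γ-lactone C1–O–C1′–C3). Then follow methylenation, lactone opening, C1′ sulfone, union with the chain, desulfonylation and acetylation.
Stereochemistry: C1 comes from a CBS reduction; C3 is relayed from C1 by the lactone tether; 3′E comes from the stabilised ylide; 7′E and 11′E are bought with (E,E)-farnesyl bromide.

Key step: step 3

Assumption: the (R)-oxazaborolidine is assigned to the (S)-alcohol by the standard model, with the quaternary carbon as the large group and CH2 as the small group.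

**Route**

Step 1
Reactants: 1 2,2-dimethylcyclopentane-1,3-dione
Product: 2 (3S)-3-hydroxy-2,2-dimethylcyclopentan-1-one
Conditions: (R)-Me-CBS (10 mol %), BH3·SMe2 (0.6 equiv), THF, −30 °C; aqueous work-up
Reagents that add atoms: none
Why: Corey–Bakshi–Shibata reduction of one of two homotopic carbonyl groups, in which the catalyst distinguishes the quaternary α-carbon from the α-CH2 and should give the (S)-carbinol, while substoichiometric borane limits diol formation.

Step 2
Reactants: 2 (3S)-3-hydroxy-2,2-dimethylcyclopentan-1-one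
Product: 4 (1S)-2,2-dimethyl-3-oxocyclopentyl 2-diazoacetate, via glyoxylate tosylhydrazone ester 3 (not isolated)
Conditions: TsNHN=CHCOCl, PhNMe2, CH2Cl2, 0 °C; then Et3N, 0 °C → rt
Reagents that add atoms: glyoxylic acid chloride p-toluenesulfonylhydrazone, Cc1ccc(cc1)S(=O)(=O)N/N=C/C(Cl)=O
Why: O-acylation by the acid chloride followed by Bamford–Stevens-type loss of sulfinate from the hydrazone is the standard one-flask diazoacetylation of hindered secondary alcohols, and it leaves the carbinol centre untouched because the quaternary α-carbon rules out β-elimination.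

Step 3
Reactants: 4 (1S)-2,2-dimethyl-3-oxocyclopentyl 2-diazoacetate
Product: 6 (1S,5S)-8,8-dimethyl-6-oxabicyclo[3.2.1]octane-2,7-dione, via bicyclic diazonium betaine 5 (not isolated)
Conditions: BF3·OEt2 (1.1 equiv), CH2Cl2 (5 mM, slow addition of 4), −78 → −20 °C; aq. NaHCO3
Reagents that add atoms: none
Why: Proposed new method: BF3 activates the ring ketone, the tethered diazo carbon adds to it (6-(enolendo)-exo-trig closure of a δ-lactone, giving the 2-oxabicyclo[3.2.1]octane betaine 5), and the ring bond antiperiplanar to C–N2+ then shifts onto the diazonium carbon with loss of N2 and return of the C=O, so the cyclopentane becomes the cyclohexane and the δ-lactone contracts to the γ-lactone by 1,2-shift, not by a second closure. The closest known reactions are the BF3-promoted ethyl diazoacetate homologation of cycloalkanones (Tiffeneau–Demjanov type) and intramolecular diazoalkane–ketone ring enlargements, whereas the ester-tethered version with migration of a quaternary carbon has not been shown. The selectivity needed is migration of the CMe2 carbon instead of the CH2 that normally moves: in the chair δ-lactone of 5 an axial N2+ would be syn-axial to one methyl of the CMe2 bridge, so N2+ should sit equatorial (the diazoester rotamer with N2 syn to C=O leads there), where it is antiperiplanar only to the C(O)–CMe2 ring bond, as in the ring contraction of diequatorial 2-aminocyclohexanols on deamination. The boron-bound oxygen is gauche to N2+, which shuts off epoxide formation. The one new stereocentre (target C3) is fixed by the tether, because the lactone can bridge only on the face of the C1–O bond set in step 1, and as a bridgehead between two carbonyl groups it cannot enolise. High dilution suppresses the bimolecular diazo–ketone reaction, which would move the CH2.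

Step 4
Reactants: 6 (1S,5S)-8,8-dimethyl-6-oxabicyclo[3.2.1]octane-2,7-dione
Product: 7 (1R,5S)-8,8-dimethyl-2-methylidene-6-oxabicyclo[3.2.1]octan-7-one
Conditions: Ph3PCH3Br, NaHMDS, THF, 0 °C; then 6, 0 °C → rt
Reagents that add atoms: methyltriphenylphosphonium bromide, C[P+](c1ccccc1)(c1ccccc1)c1ccccc1.[Br-]
Why: Wittig methylenation takes the ketone in preference to the lactone, and the bridgehead position of C3 excludes both epimerisation and retro-Claisen cleavage, since either would need a bridgehead enolate.

Step 5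
Reactants: 7 (1R,5S)-8,8-dimethyl-2-methylidene-6-oxabicyclo[3.2.1]octan-7-one
Product: 8 (1S,3R)-3-(hydroxymethyl)-2,2-dimethyl-4-methylidenecyclohexan-1-ol
Conditions: LiAlH4, Et2O, 0 °C → rt; Fieser work-up
Reagents that add atoms: none
Why: Hydride reduction of the lactone to the diol removes the tether, touches neither stereocentre and leaves the isolated 1,1-disubstituted alkene alone.

Step 6
Reactants: 8 (1S,3R)-3-(hydroxymethyl)-2,2-dimethyl-4-methylidenecyclohexan-1-ol
Product: 9 (1S,3R)-2,2-dimethyl-4-methylidene-3-[(phenylsulfanyl)methyl]cyclohexan-1-ol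
Conditions: PhSSPh, n-Bu3P, THF, rt → 50 °C
Reagents that add atoms: diphenyl disulfide, c1ccc(cc1)SSc1ccccc1
Why: In the Hata reaction only the primary alcohol forms the alkoxyphosphonium salt, and the thiolate present should displace it faster than the un-ionised, equatorial C1 hydroxyl can close on C1′.

Step 7
Reactants: 9 (1S,3R)-2,2-dimethyl-4-methylidene-3-[(phenylsulfanyl)methyl]cyclohexan-1-ol
Product: 10 (1S,3R)-3-[(benzenesulfonyl)methyl]-2,2-dimethyl-4-methylidenecyclohexan-1-ol
Conditions: (NH4)6Mo7O24·4H2O (10 mol %), 30 % H2O2, EtOH, 0 °C → rt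
Reagents that add atoms: hydrogen peroxide, OO
Why: Molybdate-catalysed peroxide oxidation takes sulfide to sulfone and is routinely compatible with isolated alkenes and secondary alcohols.

Step 8
Reactants: 11 (2E,6E)-farnesyl bromide
Product: 12 ethyl (4E,8E)-5,9,13-trimethyltetradeca-4,8,12-trienoate
Conditions: EtOAc, LDA, THF, −78 °C; then 11, DMPU, −78 → −30 °C
Reagents that add atoms: ethyl acetate, CCOC(C)=O
Why: Ester enolate alkylation by SN2 at the primary allylic bromide adds two carbons and keeps both purchased E double bonds.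

Step 9
Reactants: 12 ethyl (4E,8E)-5,9,13-trimethyltetradeca-4,8,12-trienoate
Product: 13 (4E,8E)-5,9,13-trimethyltetradeca-4,8,12-trienal
Conditions: DIBAL-H (1.1 equiv), CH2Cl2, −78 °C; Rochelle salt
Reagents that add atoms: none
Why: Partial DIBAL-H reduction stops at the aluminium hemiacetal at low temperature and releases the aldehyde on work-up.

Step 10
Reactants: 13 (4E,8E)-5,9,13-trimethyltetradeca-4,8,12-trienal
Product: 14 ethyl (2E,6E,10E)-2,7,11,15-tetramethylhexadeca-2,6,10,14-tetraenoate
Conditions: Ph3P=C(Me)CO2Et, CH2Cl2, rt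
Reagents that add atoms: ethyl 2-(triphenylphosphoranylidene)propanoate, CCOC(=O)C(C)=P(c1ccccc1)(c1ccccc1)c1ccccc1
Why: The Wittig reaction of an α-methyl stabilised ylide with an unbranched aldehyde is reliably E-selective and so sets the 3′E trisubstituted alkene.

Step 11
Reactants: 14 ethyl (2E,6E,10E)-2,7,11,15-tetramethylhexadeca-2,6,10,14-tetraenoate
Product: 15 (2E,6E,10E)-2,7,11,15-tetramethylhexadeca-2,6,10,14-tetraen-1-ol
Conditions: DIBAL-H (2.3 equiv), CH2Cl2, −78 °C; Rochelle salt
Reagents that add atoms: none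
Why: 1,2-Reduction of the enoate by DIBAL-H gives the allylic alcohol with the alkene geometry intact.

Step 12
Reactants: 15 (2E,6E,10E)-2,7,11,15-tetramethylhexadeca-2,6,10,14-tetraen-1-ol
Product: 16 (2E,6E,10E)-1-bromo-2,7,11,15-tetramethylhexadeca-2,6,10,14-tetraene
Conditions: CBr4, PPh3, CH2Cl2, −20 → 0 °C; used without storage
Reagents that add atoms: carbon tetrabromide, BrC(Br)(Br)Br
Why: The Appel reaction converts primary allylic alcohols to the bromides under neutral conditions without allylic transposition or E/Z loss.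

Step 13
Reactants: 10 (1S,3R)-3-[(benzenesulfonyl)methyl]-2,2-dimethyl-4-methylidenecyclohexan-1-ol; 16 (2E,6E,10E)-1-bromo-2,7,11,15-tetramethylhexadeca-2,6,10,14-tetraene
Product: 18 (1S,3R)-3-[(3E,7E,11E)-1-(benzenesulfonyl)-3,8,12,16-tetramethylheptadeca-3,7,11,15-tetraen-1-yl]-2,2-dimethyl-4-methylidenecyclohexan-1-ol (both C1′ epimers), via dilithiated sulfone 17 (not isolated)
Conditions: n-BuLi (2.1 equiv), THF–DMPU, −78 °C; then 16, −78 → −30 °C; H2O
Reagents that add atoms: none
Why: Alkylation of an α-sulfonyl carbanion with an allylic bromide (sulfone coupling of the Julia/Biellmann type) forms C1′–C2′ at the primary carbon without allylic shift, and the hindered lithium alkoxide next to CMe2 should stay a spectator, so no protecting group is needed.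

Step 14
Reactants: 18 (1S,3R)-3-[(3E,7E,11E)-1-(benzenesulfonyl)-3,8,12,16-tetramethylheptadeca-3,7,11,15-tetraen-1-yl]-2,2-dimethyl-4-methylidenecyclohexan-1-ol
Product: 19 (1S,3R)-2,2-dimethyl-4-methylidene-3-[(3E,7E,11E)-3,8,12,16-tetramethylheptadeca-3,7,11,15-tetraen-1-yl]cyclohexan-1-ol
Conditions: 6 % Na(Hg), Na2HPO4, MeOH–THF, −20 → 0 °C
Reagents that add atoms: none
Why: Reductive desulfonylation of a non-allylic alkyl aryl sulfone by buffered sodium amalgam replaces C–S by C–H, erases the C1′ epimer mixture and leaves the unconjugated alkenes in place.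

Step 15
Reactants: 19 (1S,3R)-2,2-dimethyl-4-methylidene-3-[(3E,7E,11E)-3,8,12,16-tetramethylheptadeca-3,7,11,15-tetraen-1-yl]cyclohexan-1-ol
Product: 20 (1S,3R)-2,2-dimethyl-4-methylidene-3-[(3E,7E,11E)-3,8,12,16-tetramethylheptadeca-3,7,11,15-tetraen-1-yl]cyclohexyl acetate
Conditions: Ac2O, pyridine, DMAP (cat.), CH2Cl2, rt
Reagents that add atoms: acetic anhydride, CC(=O)OC(C)=O
Why: DMAP-catalysed acetylation of the equatorial secondary alcohol proceeds with retention at C1 and under conditions that do not move the exocyclic alkene.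

**Compound list**

1 | 2,2-dimethylcyclopentane-1,3-dione | CC1(C)C(=O)CCC1=O | starting material
2 | (3S)-3-hydroxy-2,2-dimethylcyclopentan-1-one | O=C1CC[C@H](O)C1(C)C | intermediate
3 | (1S)-2,2-dimethyl-3-oxocyclopentyl (E)-2-(2-tosylhydrazinylidene)acetate | O=C1CC[C@H](OC(=O)/C=N/NS(=O)(=O)c2ccc(C)cc2)C1(C)C | intermediate
4 | (1S)-2,2-dimethyl-3-oxocyclopentyl 2-diazoacetate | O=C1CC[C@H](OC(=O)C=[N+]=[N-])C1(C)C | intermediate
5 | 4-diazonio-8,8-dimethyl-5-(trifluoroboranuidyloxy)-2-oxabicyclo[3.2.1]octan-3-one, N2+ equatorial on the δ-lactone chair and anti to the C5–C8 bond | F[B-](F)(F)O[C@]12CC[C@H](OC(=O)[C@@H]1[N+]#N)C2(C)C | intermediate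
6 | (1S,5S)-8,8-dimethyl-6-oxabicyclo[3.2.1]octane-2,7-dione | O=C1CC[C@@H]2OC(=O)[C@H]1C2(C)C | intermediate
7 | (1R,5S)-8,8-dimethyl-2-methylidene-6-oxabicyclo[3.2.1]octan-7-one | C=C1CC[C@@H]2OC(=O)[C@H]1C2(C)C | intermediate
8 | (1S,3R)-3-(hydroxymethyl)-2,2-dimethyl-4-methylidenecyclohexan-1-ol | C=C1CC[C@H](O)C(C)(C)[C@@H]1CO | intermediate
9 | (1S,3R)-2,2-dimethyl-4-methylidene-3-[(phenylsulfanyl)methyl]cyclohexan-1-ol | C=C1CC[C@H](O)C(C)(C)[C@@H]1CSc1ccccc1 | intermediate
10 | (1S,3R)-3-[(benzenesulfonyl)methyl]-2,2-dimethyl-4-methylidenecyclohexan-1-ol | C=C1CC[C@H](O)C(C)(C)[C@@H]1CS(=O)(=O)c1ccccc1 | intermediate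
11 | (2E,6E)-farnesyl bromide, (2E,6E)-1-bromo-3,7,11-trimethyldodeca-2,6,10-triene | BrC/C=C(\C)CC/C=C(\C)CCC=C(C)C | starting material
12 | ethyl (4E,8E)-5,9,13-trimethyltetradeca-4,8,12-trienoate | CCOC(=O)CC/C=C(\C)CC/C=C(\C)CCC=C(C)C | intermediate
13 | (4E,8E)-5,9,13-trimethyltetradeca-4,8,12-trienal | O=CCC/C=C(\C)CC/C=C(\C)CCC=C(C)C | intermediate
14 | ethyl (2E,6E,10E)-2,7,11,15-tetramethylhexadeca-2,6,10,14-tetraenoate | CCOC(=O)/C(C)=C/CC/C=C(\C)CC/C=C(\C)CCC=C(C)C | intermediate
15 | (2E,6E,10E)-2,7,11,15-tetramethylhexadeca-2,6,10,14-tetraen-1-ol | OC/C(C)=C/CC/C=C(\C)CC/C=C(\C)CCC=C(C)C | intermediate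
16 | (2E,6E,10E)-1-bromo-2,7,11,15-tetramethylhexadeca-2,6,10,14-tetraene | BrC/C(C)=C/CC/C=C(\C)CC/C=C(\C)CCC=C(C)C | intermediate
17 | dilithium salt of 10 (C1 alkoxide, C1′ sulfonyl carbanion) | C=C1CC[C@H]([O-])C(C)(C)[C@@H]1[CH-]S(=O)(=O)c1ccccc1.[Li+].[Li+] | intermediate
18 | (1S,3R)-3-[(3E,7E,11E)-1-(benzenesulfonyl)-3,8,12,16-tetramethylheptadeca-3,7,11,15-tetraen-1-yl]-2,2-dimethyl-4-methylidenecyclohexan-1-ol, both C1′ epimers | C=C1CC[C@H](O)C(C)(C)[C@@H]1C(C/C(C)=C/CC/C=C(\C)CC/C=C(\C)CCC=C(C)C)S(=O)(=O)c1ccccc1 | intermediate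
19 | (1S,3R)-2,2-dimethyl-4-methylidene-3-[(3E,7E,11E)-3,8,12,16-tetramethylheptadeca-3,7,11,15-tetraen-1-yl]cyclohexan-1-ol | C=C1CC[C@H](O)C(C)(C)[C@@H]1CC/C(C)=C/CC/C=C(\C)CC/C=C(\C)CCC=C(C)C | intermediate
20 | (1S,3R)-2,2-dimethyl-4-methylidene-3-[(3E,7E,11E)-3,8,12,16-tetramethylheptadeca-3,7,11,15-tetraen-1-yl]cyclohexyl acetate | C=C1CC[C@H](OC(C)=O)C(C)(C)[C@@H]1CC/C(C)=C/CC/C=C(\C)CC/C=C(\C)CCC=C(C)C | target

**Step count**

Total steps: 15. Longest linear sequence: 10 (steps 1–7 and 13–15). The chain branch (steps 8–12) runs in parallel.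

**Steps most likely to fail**

Step 3. The Lewis acid may destroy the diazoester, or bimolecular attack may set in, before the ester reaches the rotamer needed for closure. A betaine with axial diazonium would move the ring CH2 instead of CMe2.
- The fallback sets out from 2 and returns at 6, and it uses known reaction types only.
- Silylation (TBSCl, imidazole, DMF) gives (3S)-3-(tert-butyldimethylsilyloxy)-2,2-dimethylcyclopentan-1-one F1.
- Aldol-type addition of ethyl lithiodiazoacetate (ethyl diazoacetate, LDA, THF, −78 °C) gives the tertiary α-diazo-β-hydroxy ester F2.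
- Rh2(OAc)4 in CH2Cl2 converts it, by 1,2-alkyl shift at the rhodium carbenoid, into the ring-enlarged silyloxy β-keto ester F3.
- HF in MeCN frees the hydroxy β-keto ester F4, and catalytic TsOH in hot toluene lactonises it to 6.
- The carbon between the two carbonyl groups epimerises freely, so both epimers drain into the only lactone that can form.
- Migration of the more electron-rich quaternary carbon is expected here but is not enforced by geometry. For that reason this sequence is the fallback.

Step 13. The chelated, neopentyl-like dianion may alkylate slowly, so that proton transfer, O-alkylation or decay of the allylic bromide takes over.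
- The fallback sets out from 9 and 16 and returns at 19, bypassing 10, 17 and 18.
- Compound 9 is deprotonated (n-BuLi) and reductively lithiated with lithium di-tert-butylbiphenylide (THF, −78 °C) to the alkoxide-bearing primary alkyllithium F5.
- CuBr·SMe2 combines it with the lithium thiophenolate formed alongside to give the alkyl(phenylthio)cuprate F6.
- The cuprate is allylated by 16 at its primary carbon to give 19 directly.

Step 6. Substitution at the β-branched C1′ may be slow enough for the C1 hydroxyl to close on the activated carbon (intramolecular etherification).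
- The fallback sets out from 7 and returns at 9. It forms the C–S bond at an acetal carbon instead of by SN2.
- DIBAL-H (1 equiv, CH2Cl2, −78 °C) gives the bicyclic lactol F7.
- PhSH with catalytic BF3·OEt2 (CH2Cl2, −40 °C) gives the bicyclic O,S-acetal F8.
- Mixed hydride (LiAlH4/AlCl3, Et2O, 0 °C) cleaves the ring C–O bond through the sulfur-stabilised cation and delivers 9.

**Further compounds**

F1 | step 3 | (3S)-3-(tert-butyldimethylsilyloxy)-2,2-dimethylcyclopentan-1-one | O=C1CC[C@H](O[Si](C)(C)C(C)(C)C)C1(C)C
F2 | step 3 | ethyl 2-diazo-2-[(3S)-3-(tert-butyldimethylsilyloxy)-1-hydroxy-2,2-dimethylcyclopentyl]acetate | CCOC(=O)C(=[N+]=[N-])C1(O)CC[C@H](O[Si](C)(C)C(C)(C)C)C1(C)C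
F3 | step 3 | ethyl (3S)-3-(tert-butyldimethylsilyloxy)-2,2-dimethyl-6-oxocyclohexane-1-carboxylate | CCOC(=O)C1C(=O)CC[C@H](O[Si](C)(C)C(C)(C)C)C1(C)C
F4 | step 3 | ethyl (3S)-3-hydroxy-2,2-dimethyl-6-oxocyclohexane-1-carboxylate | CCOC(=O)C1C(=O)CC[C@H](O)C1(C)C
F5 | step 13 | dilithium (1S,3R)-3-(lithiomethyl)-type dianion: C1 alkoxide and C1′ primary carbanion of the ring unit | C=C1CC[C@H]([O-])C(C)(C)[C@@H]1[CH2-].[Li+].[Li+]
F6 | step 13 | dilithium alkyl(phenylthio)cuprate of the ring unit | C=C1CC[C@H]([O-])C(C)(C)[C@@H]1C[Cu-]Sc1ccccc1.[Li+].[Li+]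
F7 | step 6 | (1R,5S)-8,8-dimethyl-2-methylidene-6-oxabicyclo[3.2.1]octan-7-ol | C=C1CC[C@@H]2OC(O)[C@H]1C2(C)C
F8 | step 6 | (1R,5S)-8,8-dimethyl-2-methylidene-7-(phenylsulfanyl)-6-oxabicyclo[3.2.1]octane | C=C1CC[C@@H]2OC(Sc3ccccc3)[C@H]1C2(C)C
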